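How much target can the flask charged with 0.50 M substrate hold at its best, and when?

all flasks: gas phase 33 mM (held); catalyst 1 mol%

| charge | substrate | remark | time |
|---|---|---|---|
| grey | 0.34 M | run made earlier |  |
| amber | 0.75 M | run made earlier |  |
| flask | 0.50 M |  | 15 d |

- grey (time / d: target / %): 0.500: 16; 0.833: 25; 1.67: 35; 2.50: 34; 4.00: 26; 8.00: 2; 12.0: 0
- amber (time / d: target / %): 0.500: 16; 0.833: 20; 1.67: 30; 2.50: 35; 4.00: 30; 8.00: 0; 12.0: 0

(readings scatter by 2 percentage points)

- at the start none of the gas phase is in solution

1. when, up to 15 d, the flask holds most target
2. the amount of target, in percent of the substrate charged, at that time

The books are kept on the substrate, the limiting reagent while the gas phase is held: each mole charged stands as substrate, as target, or past target. Target rises while its making outruns its using up, and its peak is the crossing at which the two rates are equal. The highest readings are 35% in the grey run and 35% in the amber run, although the amber charge is twice the grey one. Their mean, 35.0%, read with the scatter of those readings, is this reckoning's estimate of the crossing height, the share of the charge standing as target where making equals using up.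

Two steps, each first order in its own species on a shared clock, peak at a height given by the ratio of their constants, the selectivity factor, whatever the speed of the clock. A factor of one gives 36.8%, and the mean of the readings lies 1.8 percentage points below that against a scatter of 2 points per reading, so this reckoning takes the factor as near one. The ledger of this flask at the crossing then reads:

c(substrate) ≈ c(target) ≈ 35.0% of the charge

past target ≈ 30.0% of the charge

The grey run puts its crossing, as read, near 2.08 d, midway between its two highest readings, and the highest amber reading stands at 2.50 d. Interpolating on the substrate charge places this flask at 2.25 d.

The forecast, reasoning that “the peak height also hardly moves”, gives 35.5% at 2.4 d, later than this reckoning.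

The flask gives 35.4% at 2.18 d.

    gas phase ⇌ dissolved gas, rate k1*(csat - [dissolved gas]) (kL = 0.00620 min⁻¹)
    substrate + dissolved gas + catalyst → catalyst + target (k = 6.30 M⁻² min⁻¹)
    dissolved gas + catalyst + target → catalyst + over-reaction product (k = 6.80 M⁻² min⁻¹)

At 2.51 d, just past the best time, this flask makes target 0.853 times as fast as it uses target up, while at 2.18 d it holds 38.2% substrate against 35.4% target, a ratio of 1.08 beside the 1.08 of the two constants. Carried to the neighbour flask charged with 0.25 mol% catalyst, the crossing height of 35.0% is the estimate for that flask, whose best is 35.4% and which at 15.0 d holds 4.75% target.

(The earlier runs and the new flask are simulated from invented constants; the scatter is artificial.)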